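The numbers are assumed.

A small charge of substrate, 2.0 mM, meets a larger charge of coupling partner, 3.60 mM, in the set-ups below, and the question is how much product each delivers.

in all of them: substrate 2.0 mM
- larch: coupling partner 3.60 mM (fed, over 0.750 min); time 1.5 min; all but coupling partner at the start; coupling partner goes in evenly over 0.750 min, the run ends at 1.5 min
- ash: coupling partner 3.60 mM; time 1.5 min; plug flow through a tube for 1.5 min, no back-mixing
- birch: coupling partner 3.60 mM; time 1.5 min; everything together in a closed stirred flask, run for 1.5 min
- alder: coupling partner 3.60 mM; a single well-mixed tank run continuously and read at steady state, 1.5 min in it on average

    substrate + coupling partner ⇌ adduct, settled at all times (K1 = 4400 M⁻¹)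
    adduct → product (k2 = 0.987 s⁻¹)
    adduct → decomposed reagent (k3 = 0.913 s⁻¹)

- the set-up with the highest amount of product at the outlet or at the end, in percent of the substrate put in ("none" if the first two lie within 2 percentage points) (larch / ash / birch / alder / none)
- amount of product at the outlet or at the end, in percent of the substrate put in, larch
- amount of product at the outlet or at the end, in percent of the substrate put in, ash
- amount of product at the outlet or at the end, in percent of the substrate put in, birch
- amount of product at the outlet or at the end, in percent of the substrate put in, alder

- the stated concentrations are those of everything mixed, before any reaction; amounts are the same in each set-up
- the feed brings no volume worth counting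
- run time (larch): 1.5 min

Follow one substrate molecule, and build the flask up step by step. With the step to product as the sole way out of the adduct, each molecule that binds ends as product, and substrate, at 2.0 mM against 3.60 mM of coupling partner, is the limiting reagent, so the yield heads for 100%. Now add the step to decomposed reagent. The adduct stands at a fork with two first-order exits, so its chance of becoming product is the fork share φ, the rate constant toward product divided by the sum of both: 51.9%. This is the selectivity of the fork, and no concentration enters it. Now add the balance. An adduct that falls apart gives free substrate, whose one way on is the adduct again, so the return trip leaves φ as it was.

Time remains. Once the substrate charge has reacted, 1.60 mM of coupling partner stays, and K₁ times that is 7.04, so 87.6% of the unfinished substrate sits as adduct. That pool empties with a mean life of 0.601 s. This is far shorter than the run, which lasts 150 such lives, and larch still has 74.9 of them after its feed ends. I therefore put larch, ash and birch at φ. The alder tank keeps back a share of 0.663%, which gives 51.6%, a gap of 0.34 percentage points, smaller than the margin of 2 points.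

The forecast agrees with this reckoning: 51.9% for larch, 51.9% for ash, 51.9% for birch and 51.6% for alder, with best none. It holds that the substrate is essentially used up, “even in the tank, which falls only a few tenths short”.

The simulation gives 51.9% for larch, 51.9% for ash, 51.9% for birch and 51.6% for alder, so best is none. In larch, coupling partner went in over the first 0.750 min, reaching at most 1.60 mM, while the adduct drained down both exits from a substrate charge of 2.00 mM, and the yield reached φ, 51.9%. In the alder tank, both exits ran steadily with 1.60 mM of coupling partner and 0.00165 mM of substrate present, and 0.581% of the charge stood as adduct. The same tank at 3 times the residence time reads 51.8%, close to φ at 51.9%.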